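The runs are simulated with constants of no real substance; scatter was added.

Monomer units are conserved: each one charged stands as free monomer, in a chain, in quenched substrate or with a dead end. So I need the level of free monomer and the toll of the protic impurity.

| setting | summer | autumn | flask |
|---|---|---|---|
| free monomer | 0.050 M | 0.050 M | 0.050 M |
| protic impurity | 1.7 mM | 3.8 mM | 2.50 mM |
| initiator | 0.60 mM | 0.60 mM | 0.60 mM |
| remark | run made earlier | run made earlier |  |
| time |  |  | 6.0 h |

| run | time / h | monomer in chains / % | free monomer / % |
|---|---|---|---|
| summer | 0.417 | 81.8 | 15.5 |
| summer | 0.667 | 81.8 | 13.8 |
| summer | 1.00 | 80.9 | 15.4 |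
| summer | 2.00 | 81.8 | 14.2 |
| summer | 3.00 | 80.9 | 14.8 |
| summer | 5.00 | 82.2 | 14.9 |
| autumn | 0.333 | 78.6 | 15.7 |
| autumn | 1.00 | 77.9 | 13.9 |
| autumn | 1.50 | 77.7 | 13.8 |
| autumn | 2.50 | 77.7 | 14.6 |
| autumn | 4.00 | 77.1 | 14.4 |
| autumn | 5.00 | 76.6 | 14.5 |

(scatter of a reading: 0.5 percentage points)

- average number of monomer units in a chain (chains begun, living or dead) at 6.0 h
- part of the free monomer that has reacted at 6.0 h

- the average divides the monomer in chains by the number of chains begun, living and dead together
- candidate steps: free monomer + initiator -> living end + monomer in chains; free monomer + living end -> monomer in chains + living end; monomer in chains + living end -> free monomer + living end; protic impurity + free monomer -> quenched substrate; living end + monomer in chains -> dead end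
- the earlier runs do not show the number of chains; that part of a forecast is a guess

I read the columns against each other. Free monomer averages 14.8% in summer and 14.5% in autumn, though autumn carries about twice the impurity. Summer's first reading, at 0.417 h, already stands at 15.5%. Monomer in chains averages 81.6% and 77.6%, a drop of 4 percentage points, while the impurity charges differ by 4.2 points. So I count one monomer lost per impurity.

The free-monomer means together read 7.31 mM. I take this reading as the floor, the free-monomer concentration at which chains shed units as fast as they add them, the equilibrium monomer concentration. I carry it as a concentration, an assumption that the equal charges of these runs cannot test.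

For the flask, 0.050 M less the floor less 2.50 mM of impurity leaves 40.2 mM for chains and dead ends together, which I book as chains, and the part reacted, quenched monomer counted, is 85.4%. If each initiator starts one chain, a guess, since the runs do not show chains, the average is 67.0.

The forecast gives 67 and 85.4%, and it reads the level the same way: “this is a propagation–depropagation ceiling”.

The flask gives 66.2 and 85.4%.

    free monomer + initiator → living end + monomer in chains (k = 0.800 M⁻¹ s⁻¹)
    free monomer + living end → monomer in chains + living end, rate k2*[living end]*[free monomer] (k = 5.60 M⁻¹ s⁻¹)
    monomer in chains + living end → free monomer + living end, rate k3*[living end] as long as [monomer in chains] is above zero (k = 0.0410 s⁻¹)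
    protic impurity + free monomer → quenched substrate (k = 0.0790 M⁻¹ s⁻¹)
    living end + monomer in chains → dead end (k = 0.00150 M⁻¹ s⁻¹)

In the flask, free monomer stands at 14.6% of its charge, and the floor as I read it is 14.6% of that charge. At 6.0 h the half-life of free monomer by the step into chains is 0.21 h, short against that time, and monomer in chains is made and used at a ratio of 0.999. A neighbour charged with 0.013 M of free monomer tests the floor as a concentration: the floor is 56.2% of that charge, and the neighbour ends with 56.2% free monomer and an average chain of 5.22.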